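4 questions stood on the bench when I handed over, so I left this note with them.

| flask | starting material | second nucleophile | protic impurity | solid first nucleophile | remark | time |
|---|---|---|---|---|---|---|
| larch | 0.10 M | 0.20 M | 0.10 M | 0.25 M | run made earlier |  |
| birch | 0.050 M | 0.20 M | 0.10 M | 0.25 M | run made earlier |  |
| maple | 0.075 M | 0.20 M | 0.10 M | 0.25 M | run made earlier |  |
| noon | 0.10 M | 0.200 M (fed, over 20 h) | 0.100 M | 0.250 M | all else is in the flask from the start; the feed brings no volume worth counting | 2.0 d |
| dawn | 0.10 M (fed, over 20 h) | 0.200 M | 0.100 M | 0.250 M | all else is in the flask from the start; the feed brings no volume worth counting | 2.0 d |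
| summer | 0.10 M | 0.200 M | 0.100 M | 0.250 M | everything together at the start | 2.0 d |

- larch (time / h: solvolysis product / %, target / %): 4.00: 2.8, 0; 8.00: 4.9, 0.4; 20.0: 15.9, 1.1; 50.0: 28.7, 6.8
- birch (time / h: solvolysis product / %, target / %): 5.00: 3.1, 0; 15.0: 10.7, 1.3; 25.0: 17.0, 4.2; 40.0: 23.8, 4.5
- maple (time / h: solvolysis product / %, target / %): 5.00: 3.3, 0.8; 15.0: 10.9, 2.5; 25.0: 15.6, 1.0; 40.0: 25.2, 5.5

(scatter of a reading: 1 percentage point)

* the flask that comes out highest in amount of solvolysis product, in percent of the starting material charged, or "all alike" when all lie within 1.5 percentage points (noon / dawn / summer / all alike)
* solvolysis product at the end, in percent of the starting material charged, noon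
* solvolysis product at the end, in percent of the starting material charged, dawn
* solvolysis product at the end, in percent of the starting material charged, summer

- the numbers in the tables scatter by 1 percentage point (one standard deviation)
- at the start none of the solid first nucleophile is in solution
- a reading or a percentage of target counts all its forms, free or not

At 40.0 h, birch read 23.8% solvolysis product and maple 25.2%, though maple was charged 1.50 times as heavily. So I took the rate to follow starting material's own concentration, a pseudo-first-order loss. I named s the share of the remaining starting material that goes to solvolysis product each hour, with second nucleophile and protic impurity charged as in these runs, reckoned as if starting material went nowhere else. Larch's last reading gave s = 0.00677 /h, and after a stay t the product is one minus exp(−s·t).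

Summer and noon held their starting material for the whole 2.0 d, so I reckoned 27.7% for both. Dawn's starting material, fed steadily, stayed 38.0 h on average, which gave 22.7%. I asked my successor to keep dawn's feed steady, since that mean stay rests on it.

The forecast said 28.6% for noon, 23% for dawn and 28% for summer, with noon highest; its noon stood 0.90 percentage points above mine. On noon it warned: “The runs never varied the second nucleophile”.

| flask | from s | forecast | result |
|---|---|---|---|
| noon | 27.7% | 28.6% | 35.7% |
| dawn | 22.7% | 23% | 23.5% |
| summer | 27.7% | 28% | 27.6% |

    solid first nucleophile ⇌ first nucleophile, rate k1*(cs1 - [first nucleophile]) while solid is left; crystals form when [first nucleophile] > cs1 (solubility = 0.0510 M, k = 0.0187 /h)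
    starting material → intermediate (k = 0.0231 /h)
    intermediate → solvolysis product (k = 14.0 /h)
    second nucleophile + protic impurity → quenched reagent (k = 4.01 /M/h)
    second nucleophile + target ⇌ idle adduct, settled at all times (K = 12.0 /M)
    first nucleophile + intermediate → target (k = 242 /M/h)
    second nucleophile + intermediate → other capture product (k = 196 /M/h)

Noon ran 8 points over s, and at the end it held 24.7% other capture product against summer's 33.0%. Of the effects tried on the gap between noon and dawn, the largest single one was the low solubility of first nucleophile: the run without it cut that gap from 12 points to 2.8 points. For dawn read at 3.0 d, the mean stay became 62.0 h, so s gave 34.3%; the computed flask gave 30.9%.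

(The readings come from a simulation for an exercise, and the scatter is random.)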